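**Strategy.** The route rests on cutting ring B at C6–C7. This turns ring A into an achiral 4,4-disubstituted cyclohexa-2,5-dienone, because the quaternary C12 lies para to C15 in ring A; C12 carries a 2-oxopropyl arm (C4–C6) and the nitrogen arm (C11–C9). One amine-catalysed 5-exo Michael addition of the methyl-ketone enamine carbon C6 to one enantiotopic β-carbon (C7) closes ring B, sets C7 and C12 together, and leaves the C13=C14–C15=O enone for the ring A oxygens. In the precursor the nitrogen is fully substituted (Boc and the masked C1–C3 aldehyde arm), so no N–H can add to the dienone and the azonine later closes at C4 by intramolecular aldol condensation.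

Key step: step 7

**Remarks**
- Numbering: azonine N–C1–C2–C3=C4–C12–C11–C10–C9; ring B C4–C5–C6–C7–C12; ring A C12–C13–C14–C15–C8–C7. The α-face of ring A is the face on which the ring B bonds C12–C4 and C7–C6 lie; the β-face carries C11 and H-7. The target is (7S,12S,13S,15S), with both acetoxy groups α and the C15 methyl β.
- Assumption: 1, 2, 5 and 9 are taken as commercial. Which pseudoenantiomer of the cinchona amine leads to (3aR,7aR)-14 cannot be predicted with certainty and is to be fixed in a preliminary run.

**Route**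

Step 1
Reactants: 1 5-bromopentanenitrile; 2 2-(2-aminoethyl)-1,3-dioxolane
Product: 4 tert-butyl N-(4-cyanobutyl)-N-[2-(1,3-dioxolan-2-yl)ethyl]carbamate, via secondary amino nitrile 3 (not isolated)
Conditions: 2 (3 equiv), K2CO3, MeCN, 60 °C; aqueous wash; then Boc2O, Et3N, CH2Cl2, rt
Reagents that add atoms: di-tert-butyl dicarbonate, CC(C)(C)OC(=O)OC(=O)OC(C)(C)C
Why: SN2 N-alkylation of the primary amine by the unhindered primary bromide (excess amine limits dialkylation) followed by carbamoylation should give a nitrogen with no N–H that already carries the masked C1–C3 aldehyde arm.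

Step 2
Reactants: 4 tert-butyl N-(4-cyanobutyl)-N-[2-(1,3-dioxolan-2-yl)ethyl]carbamate; 5 propargyl bromide
Product: 6 racemic tert-butyl N-(4-cyanohept-6-yn-1-yl)-N-[2-(1,3-dioxolan-2-yl)ethyl]carbamate
Conditions: LiN(i-Pr)2 (1.05 equiv), THF, −78 °C; then 5, −78 → −30 °C
Reagents that add atoms: none
Why: α-Alkylation of the lithiated nitrile with a reactive propargylic bromide should place C4–C6 on the future quaternary carbon C12, the racemic stereocentre being erased later at the dienone stage.

Step 3
Reactants: 6 racemic tert-butyl N-(4-cyanohept-6-yn-1-yl)-N-[2-(1,3-dioxolan-2-yl)ethyl]carbamate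
Product: 8 racemic tert-butyl N-[2-(1,3-dioxolan-2-yl)ethyl]-N-(4-formylhept-6-yn-1-yl)carbamate, via aluminium aldiminate 7 (not isolated)
Conditions: i-Bu2AlH (1.2 equiv), toluene, −78 °C; then aqueous potassium sodium tartrate, pH 5 buffer, 0 °C
Reagents that add atoms: water, O
Why: Partial reduction of the nitrile by i-Bu2AlH stops at the N-aluminated aldimine at −78 °C, which hydrolyses to the α-branched aldehyde on a mildly acidic work-up that the dioxolane and the Boc group tolerate.

Step 4
Reactants: 8 racemic tert-butyl N-[2-(1,3-dioxolan-2-yl)ethyl]-N-(4-formylhept-6-yn-1-yl)carbamate; 9 methyl vinyl ketone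
Product: 11 racemic tert-butyl N-[2-(1,3-dioxolan-2-yl)ethyl]-N-{3-[4-oxo-1-(prop-2-yn-1-yl)cyclohex-2-en-1-yl]propyl}carbamate, via keto aldehyde Michael adduct 10 (not isolated)
Conditions: 9 (1.5 equiv), KOH (0.15 equiv), EtOH, 0 °C → rt; then 60 °C
Reagents that add atoms: none
Why: Robinson annulation, in which the α-branched aldehyde enolate adds to the enone and the new methyl ketone closes onto the now non-enolisable aldehyde with dehydration, is the standard entry to 4,4-disubstituted cyclohex-2-enones.

Step 5
Reactants: 11 racemic tert-butyl N-[2-(1,3-dioxolan-2-yl)ethyl]-N-{3-[4-oxo-1-(prop-2-yn-1-yl)cyclohex-2-en-1-yl]propyl}carbamate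
Product: 12 tert-butyl N-[2-(1,3-dioxolan-2-yl)ethyl]-N-{3-[4-oxo-1-(prop-2-yn-1-yl)cyclohexa-2,5-dien-1-yl]propyl}carbamate
Conditions: IBX (2.5 equiv), DMSO/PhF (1:2), 75 °C
Reagents that add atoms: none
Why: IBX-mediated α,β-dehydrogenation of the saturated CH2–CH2 edge of the enone should give the cross-conjugated dienone, which removes the C12 stereocentre and creates the mirror plane needed for desymmetrisation.

Step 6
Reactants: 12 tert-butyl N-[2-(1,3-dioxolan-2-yl)ethyl]-N-{3-[4-oxo-1-(prop-2-yn-1-yl)cyclohexa-2,5-dien-1-yl]propyl}carbamate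
Product: 13 4-(2-oxopropyl)-4-{3-[(tert-butoxycarbonyl)(2-(1,3-dioxolan-2-yl)ethyl)amino]propyl}cyclohexa-2,5-dien-1-one
Conditions: Ph3PAuNTf2 (2 mol%), 1,4-dioxane/H2O (10:1), 60 °C
Reagents that add atoms: water, O
Why: Gold-catalysed Markovnikov hydration of the terminal alkyne gives the methyl ketone under near-neutral conditions, so the ketone appears only once the dienone is in place and no base or amine is present to start a racemic cyclisation.

Step 7
Reactants: 13 4-(2-oxopropyl)-4-{3-[(tert-butoxycarbonyl)(2-(1,3-dioxolan-2-yl)ethyl)amino]propyl}cyclohexa-2,5-dien-1-one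
Product: 14 tert-butyl N-[2-(1,3-dioxolan-2-yl)ethyl]-N-{3-[(3aR,7aR)-2,6-dioxo-1,2,3,6,7,7a-hexahydro-3aH-inden-3a-yl]propyl}carbamate (cis-fused enone dione; 7R,12R in the numbering above)
Conditions: 9-amino-9-deoxy-epi-quinine or 9-amino-9-deoxy-epi-quinidine (20 mol%; the pseudoenantiomer that delivers 14), 2-nitrobenzoic acid (40 mol%), toluene, 35 °C
Reagents that add atoms: none
Why: The primary amine condenses with the unhindered C5 methyl ketone, the iminium tautomerises to the terminal enamine, and its carbon C6 adds in a conjugate sense to C7 of one enone arm while the acid co-catalyst activates that enone, after which hydrolysis releases the catalyst. The closest known reaction type is the amine-catalysed enantioselective intramolecular Michael desymmetrisation of 4,4-disubstituted cyclohexa-2,5-dienones through the enamine of a tethered carbonyl group. Ring B closes in the 5-exo-trig mode, and the three-atom tether C12–C4–C5 allows only the cis ring fusion. C7 and C12 are set together by the catalyst, which selects one of the two enantiotopic enone arms, and the pseudoenantiomeric catalyst pair gives access to either antipode. The step needs enamine formation toward CH3 (the C4 enamine could only close a three-membered ring and is unproductive) and chemoselectivity over hetero-Michael addition, which the substrate secures because the nitrogen bears no N–H and the aldehyde is masked as a dioxolane.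

Step 8
Reactants: 14 tert-butyl N-[2-(1,3-dioxolan-2-yl)ethyl]-N-{3-[(3aR,7aR)-2,6-dioxo-1,2,3,6,7,7a-hexahydro-3aH-inden-3a-yl]propyl}carbamate
Product: 15 C5 ethylene ketal of 14 (spiro-1,3-dioxolane at C5; C13=C14–C15=O enone intact)
Conditions: (TMSOCH2)2 (1.3 equiv), TMSOTf (5 mol%), CH2Cl2, −78 °C; pyridine quench
Reagents that add atoms: 1,2-bis(trimethylsilyloxy)ethane, C[Si](C)(C)OCCO[Si](C)(C)C
Why: Silyl-triflate-catalysed ketalisation at −78 °C is kinetically selective for the saturated cyclopentanone C5 over the conjugated C15 ketone, so C5 is masked before hydride and methyl nucleophiles are used.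

Step 9
Reactants: 15 C5 ethylene ketal of 14
Product: 16 allylic alcohol (C15–OH on the α-face, C13=C14 retained, C5 ketal)
Conditions: NaBH4, CeCl3·7H2O, MeOH, −78 °C
Reagents that add atoms: none
Why: Luche 1,2-reduction, in which hydride should enter axially from the convex β-face (the face of H-7, away from ring B), places the C15 hydroxyl on the α-face where it can direct the next step.

Step 10
Reactants: 16 allylic alcohol (15α-OH)
Product: 17 13α,14α-epoxy-15α-alcohol (C5 ketal)
Conditions: VO(acac)2 (5 mol%), t-BuOOH (1.5 equiv), CH2Cl2, 0 °C → rt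
Reagents that add atoms: tert-butyl hydroperoxide, CC(C)(C)OO
Why: Vanadium-catalysed hydroxyl-directed epoxidation transfers oxygen only through the vanadate ester of the allylic alcohol, so the C13–C14 epoxide forms syn to the α-hydroxyl and the C13–O bond is set on the α-face.

Step 11
Reactants: 17 13α,14α-epoxy-15α-alcohol
Product: 18 13α,14α-epoxy-15-ketone (C5 ketal)
Conditions: Dess–Martin periodinane, NaHCO3, CH2Cl2, 0 °C → rt
Reagents that add atoms: none
Why: Dess–Martin oxidation of the secondary alcohol gives the α,β-epoxy ketone without touching the epoxide, the two dioxolanes or the carbamate.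

Step 12
Reactants: 18 13α,14α-epoxy-15-ketone
Product: 19 13α-hydroxy-15-ketone (C14 now CH2; C5 ketal)
Conditions: SmI2 (2.5 equiv), THF/MeOH (2:1), −90 °C
Reagents that add atoms: none
Why: In this SmI2 reduction of an α,β-epoxy ketone the C15 ketyl can break only the Cα–O bond (C14–O), so the β-hydroxy ketone forms with the C13 configuration retained and without reliance on trans-diaxial epoxide opening.

Step 13
Reactants: 19 13α-hydroxy-15-ketone
Product: 20 13α-triethylsilyloxy-15-ketone (C5 ketal)
Conditions: Et3SiCl, imidazole, DMF, 0 °C → rt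
Reagents that add atoms: chlorotriethylsilane, CC[Si](Cl)(CC)CC
Why: Silylation masks the C13 hydroxyl so that the methyl addition meets no alkoxide (no retro-aldol or β-elimination), and the ether is shed later in the acidic hydrolysis.

Step 14
Reactants: 20 13α-triethylsilyloxy-15-ketone
Product: 21 13α-triethylsilyloxy-15α-hydroxy-15β-methyl compound (C5 ketal)
Conditions: MeAl(OAr)2 (Ar = 2,6-di-tert-butyl-4-methylphenyl; 3 equiv, from Me3Al and ArOH), toluene, −78 °C; then MeLi (3 equiv), −78 °C
Reagents that add atoms: methyllithium, [Li]C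
Why: 1,2-Addition of methyllithium to the ketone complexed by the bulky aluminium bis(aryloxide), which blocks the equatorial trajectory, should deliver CH3 axially from the β-face and leave the C15 hydroxyl equatorial on the α-face, cis to the C13 oxygen.

Step 15
Reactants: 21 13α-triethylsilyloxy-15α-hydroxy-15β-methyl compound
Product: 22 keto aldehyde diol (C5 ketone, N-Boc-N-(3-oxopropyl) arm, 13α,15α-diol, 15β-methyl)
Conditions: 1 M HCl (aq)/THF (1:3), rt
Reagents that add atoms: water, O
Why: Acid-catalysed acetal hydrolysis unmasks the C5 ketone and the C3 aldehyde and removes the silyl ether in one operation, under aqueous conditions too mild to cleave the Boc group or ionise the tertiary alcohol.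

Step 16
Reactants: 22 keto aldehyde diol
Product: 24 N-Boc azonine enone diol ((3E)-C3=C4–C5=O, 13α,15α-diol), via nine-membered β-hydroxy ketone 23 (not isolated)
Conditions: K2CO3 (3 equiv), MeOH, 0.003 M (slow addition), 45 °C
Reagents that add atoms: none
Why: In this intramolecular aldol condensation under reversible enolisation only the C4 enolate can reach the tethered aldehyde through a fused nine-membered ring (C6 would need a bridged ten-membered ring), and E1cB dehydration inside that ring gives the enone with C2 cis to C12, which is the E geometry of the target.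

Step 17
Reactants: 24 N-Boc azonine enone diol
Product: 25 azonine enone diol as the free secondary amine
Conditions: CF3CO2H/CH2Cl2 (1:4), 0 °C; aqueous NaHCO3
Reagents that add atoms: none
Why: Acidolysis of the tert-butyl carbamate (loss of isobutene and CO2) is placed while both hydroxyls are still free, because a tertiary acetate would ionise under these conditions.

Step 18
Reactants: 25 azonine enone diol (free amine)
Product: 26 N-formyl azonine enone diol
Conditions: HCO2CH2CF3 (3 equiv), THF, 50 °C
Reagents that add atoms: 2,2,2-trifluoroethyl formate, O=COCC(F)(F)F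
Why: N-Formylation with an activated formate ester is chemoselective for the secondary amine over the hindered secondary and tertiary alcohols.

Step 19
Reactants: 26 N-formyl azonine enone diol
Product: 27 target, (7S,12S,13S,15S,3E)-13α,15α-diacetoxy-15β-methyl N-formyl azonine enone (CNP0137427.1)
Conditions: Ac2O, DMAP, Et3N, CH2Cl2, 40 °C
Reagents that add atoms: acetic anhydride, CC(=O)OC(C)=O
Why: DMAP-catalysed acylation esterifies the secondary C13 and the tertiary C15 hydroxyl with retention at both carbons and completes the target.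

**Compound list**

1 | 5-bromopentanenitrile | N#CCCCCBr | starting material
2 | 2-(2-aminoethyl)-1,3-dioxolane | NCCC1OCCO1 | starting material
3 | 5-{[2-(1,3-dioxolan-2-yl)ethyl]amino}pentanenitrile | N#CCCCCNCCC1OCCO1 | intermediate
4 | tert-butyl N-(4-cyanobutyl)-N-[2-(1,3-dioxolan-2-yl)ethyl]carbamate | N#CCCCCN(CCC1OCCO1)C(=O)OC(C)(C)C | intermediate
5 | propargyl bromide (3-bromoprop-1-yne) | C#CCBr | starting material
6 | tert-butyl N-(4-cyanohept-6-yn-1-yl)-N-[2-(1,3-dioxolan-2-yl)ethyl]carbamate (racemic) | N#CC(CC#C)CCCN(CCC1OCCO1)C(=O)OC(C)(C)C | intermediate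
7 | N-(diisobutylaluminio) aldimine of 8 (racemic) | C#CCC(C=N[Al](CC(C)C)CC(C)C)CCCN(CCC1OCCO1)C(=O)OC(C)(C)C | intermediate
8 | tert-butyl N-[2-(1,3-dioxolan-2-yl)ethyl]-N-(4-formylhept-6-yn-1-yl)carbamate (racemic) | O=CC(CC#C)CCCN(CCC1OCCO1)C(=O)OC(C)(C)C | intermediate
9 | methyl vinyl ketone (but-3-en-2-one) | CC(=O)C=C | starting material
10 | tert-butyl N-[2-(1,3-dioxolan-2-yl)ethyl]-N-[4-formyl-7-oxo-4-(prop-2-yn-1-yl)octyl]carbamate (racemic) | CC(=O)CCC(C=O)(CC#C)CCCN(CCC1OCCO1)C(=O)OC(C)(C)C | intermediate
11 | tert-butyl N-[2-(1,3-dioxolan-2-yl)ethyl]-N-{3-[4-oxo-1-(prop-2-yn-1-yl)cyclohex-2-en-1-yl]propyl}carbamate (racemic) | C#CCC1(CCCN(CCC2OCCO2)C(=O)OC(C)(C)C)C=CC(=O)CC1 | intermediate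
12 | tert-butyl N-[2-(1,3-dioxolan-2-yl)ethyl]-N-{3-[4-oxo-1-(prop-2-yn-1-yl)cyclohexa-2,5-dien-1-yl]propyl}carbamate | C#CCC1(CCCN(CCC2OCCO2)C(=O)OC(C)(C)C)C=CC(=O)C=C1 | intermediate
13 | 4-(2-oxopropyl)-4-{3-[(tert-butoxycarbonyl)(2-(1,3-dioxolan-2-yl)ethyl)amino]propyl}cyclohexa-2,5-dien-1-one (key-step precursor) | CC(=O)CC1(CCCN(CCC2OCCO2)C(=O)OC(C)(C)C)C=CC(=O)C=C1 | intermediate
14 | tert-butyl N-[2-(1,3-dioxolan-2-yl)ethyl]-N-{3-[(3aR,7aR)-2,6-dioxo-1,2,3,6,7,7a-hexahydro-3aH-inden-3a-yl]propyl}carbamate (key-step product, cis-fused) | C1=CC(=O)C[C@H]2CC(=O)C[C@]21CCCN(CCC3OCCO3)C(=O)OC(C)(C)C | intermediate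
15 | C5 ethylene ketal of 14 (enone C13=C14–C15=O intact) | C1=CC(=O)C[C@H]2CC3(OCCO3)C[C@]21CCCN(CCC4OCCO4)C(=O)OC(C)(C)C | intermediate
16 | allylic alcohol, 15α-OH, C13=C14, C5 ketal | C1=C[C@@H](O)C[C@H]2CC3(OCCO3)C[C@]21CCCN(CCC4OCCO4)C(=O)OC(C)(C)C | intermediate
17 | 13α,14α-epoxy-15α-alcohol, C5 ketal | O1[C@H]2[C@@H]1[C@@H](O)C[C@H]3CC4(OCCO4)C[C@]32CCCN(CCC5OCCO5)C(=O)OC(C)(C)C | intermediate
18 | 13α,14α-epoxy-15-ketone, C5 ketal | O1[C@H]2[C@@H]1C(=O)C[C@H]3CC4(OCCO4)C[C@]32CCCN(CCC5OCCO5)C(=O)OC(C)(C)C | intermediate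
19 | 13α-hydroxy-15-ketone, C5 ketal | O[C@H]1CC(=O)C[C@H]2CC3(OCCO3)C[C@]21CCCN(CCC4OCCO4)C(=O)OC(C)(C)C | intermediate
20 | 13α-triethylsilyloxy-15-ketone, C5 ketal | CC[Si](CC)(CC)O[C@H]1CC(=O)C[C@H]2CC3(OCCO3)C[C@]21CCCN(CCC4OCCO4)C(=O)OC(C)(C)C | intermediate
21 | 13α-triethylsilyloxy-15α-hydroxy-15β-methyl compound, C5 ketal | CC[Si](CC)(CC)O[C@H]1C[C@@](C)(O)C[C@H]2CC3(OCCO3)C[C@]21CCCN(CCC4OCCO4)C(=O)OC(C)(C)C | intermediate
22 | keto aldehyde diol: C5 ketone, N-Boc-N-(3-oxopropyl) arm, 13α,15α-diol, 15β-methyl | O[C@H]1C[C@@](C)(O)C[C@H]2CC(=O)C[C@]21CCCN(CCC=O)C(=O)OC(C)(C)C | intermediate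
23 | nine-membered aldol adduct (C3 carbinol; C3 and C4 configurations not controlled) | O[C@H]1C[C@@](C)(O)C[C@H]2CC(=O)C3C(O)CCN(C(=O)OC(C)(C)C)CCC[C@@]321 | intermediate
24 | N-Boc azonine (3E)-enone 13α,15α-diol | O[C@H]1C[C@@](C)(O)C[C@H]2CC(=O)/C3=C/CCN(C(=O)OC(C)(C)C)CCC[C@@]321 | intermediate
25 | azonine (3E)-enone 13α,15α-diol, free secondary amine | O[C@H]1C[C@@](C)(O)C[C@H]2CC(=O)/C3=C/CCNCCC[C@@]321 | intermediate
26 | N-formyl azonine (3E)-enone 13α,15α-diol | O[C@H]1C[C@@](C)(O)C[C@H]2CC(=O)/C3=C/CCN(C=O)CCC[C@@]321 | intermediate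
27 | (7S,12S,13S,15S,3E)-13α,15α-diacetoxy-15β-methyl N-formyl azonine enone, CNP0137427.1 | CC(=O)O[C@H]1C[C@@](C)(OC(C)=O)C[C@H]2CC(=O)/C3=C/CCN(C=O)CCC[C@@]321 | target

**Step count.** Total: 19 steps. Longest linear sequence: 19 steps (1 → 27; the route is fully linear).

**Steps most likely to fail**

1. Step 16 (nine-membered ring closure). The medium ring may close slowly, so that intermolecular aldol oligomerisation, closure through C6, or base-induced β-elimination of the carbamate nitrogen from the β-amido aldehyde (loss of the C1–C3 arm) takes over. The fallback sets out from 22 and changes the bond-forming mode from enolate plus aldehyde under base to enol plus iminium ion under buffered acid. Stoichiometric morpholinium trifluoroacetate in THF at 60 °C under high dilution converts the aldehyde into its iminium ion, which the C4 enol of the ketone attacks in a reversible intramolecular Mannich reaction to give the nine-membered β-morpholino ketone F1. Warming with NaOAc/AcOH eliminates morpholine (retro-aza-Michael) and the route is rejoined at 24.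

2. Step 7 (key step). The catalyst may discriminate poorly between the two enantiotopic enone arms, or enamine formation may be slow enough for an uncatalysed racemic cyclisation to compete. The fallback sets out from 12 and replaces enamine catalysis by hydrogen-bond/Brønsted-base catalysis on a more acidic donor, forming the same C6–C7 bond and the same ring B. Silver-catalysed carboxylation of the terminal alkyne with CO2 and O-allylation in the same flask (AgI cat., Cs2CO3, CO2, DMF; then allyl bromide) gives the allyl but-2-ynoate F2. Gold-catalysed hydration (Ph3PAuNTf2, wet dioxane) gives the β-keto ester F3, still on the achiral dienone. A quinine-derived bifunctional squaramide (10 mol%, CH2Cl2, rt) deprotonates the 1,3-dicarbonyl unit and directs C6 to one enone arm, giving the cis-fused bicyclic β-keto ester F4. Pd(PPh3)4 with morpholine removes the allyl group, the β-keto acid decarboxylates, and the route is rejoined at 14.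

3. Step 14 (axial methyl delivery). Attack along the equatorial trajectory would give the C15 epimer if complexation by the aluminium reagent is incomplete, and enolisation with β-elimination of the silyloxy group may also intervene. The fallback sets out from 20 and builds the carbinol in two stages through an epoxide. Dimethylsulfonium methylide (Me3S+ I−, KN(SiMe3)2, THF, 0 °C; Corey–Chaykovsky reaction) adds irreversibly along the axial trajectory and closes to the spiro-epoxide F5, with CH2 on the β-face and oxygen on the α-face. LiEt3BH opens the epoxide at the primary carbon and the route is rejoined at 21.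

**Further compounds**

F1 | step 16 | nine-membered β-morpholino ketone (Mannich base at C3; C3 and C4 configurations not controlled), N-Boc, 13α,15α-diol | O[C@H]1C[C@@](C)(O)C[C@H]2CC(=O)C3C(N4CCOCC4)CCN(C(=O)OC(C)(C)C)CCC[C@@]321
F2 | step 7 | allyl 4-[1-(3-{(tert-butoxycarbonyl)[2-(1,3-dioxolan-2-yl)ethyl]amino}propyl)-4-oxocyclohexa-2,5-dien-1-yl]but-2-ynoate | C=CCOC(=O)C#CCC1(CCCN(CCC2OCCO2)C(=O)OC(C)(C)C)C=CC(=O)C=C1
F3 | step 7 | allyl 4-[1-(3-{(tert-butoxycarbonyl)[2-(1,3-dioxolan-2-yl)ethyl]amino}propyl)-4-oxocyclohexa-2,5-dien-1-yl]-3-oxobutanoate | C=CCOC(=O)CC(=O)CC1(CCCN(CCC2OCCO2)C(=O)OC(C)(C)C)C=CC(=O)C=C1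
F4 | step 7 | cis-fused bicyclic β-keto ester: 14 bearing an allyloxycarbonyl group at C6 (C6 configuration not controlled) | C1=CC(=O)C[C@H]2C(C(=O)OCC=C)C(=O)C[C@]21CCCN(CCC3OCCO3)C(=O)OC(C)(C)C
F5 | step 14 | C15 spiro-epoxide of 20 (CH2 β, O α), 13α-triethylsilyloxy, C5 ketal | CC[Si](CC)(CC)O[C@H]1C[C@@]3(OC3)C[C@H]2CC4(OCCO4)C[C@]21CCCN(CCC5OCCO5)C(=O)OC(C)(C)C
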